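All runs were computed with made-up constants, and the scatter is random.

The closed, stirred vessel makes target from starting material and coupling partner, and in both earlier flasks the target then falls again.

| setting | noon | autumn | teal | green |
|---|---|---|---|---|
| starting material | 10 mM | 15 mM | 20 mM | 20 mM |
| coupling partner | 1.3 equiv | 1.3 equiv | 1.30 equiv | 1.30 equiv |
| second substrate | 5 equiv | 5 equiv | 5.00 equiv | 5.00 equiv |
| protic impurity | 1 mM | 1 mM | 1.00 mM | 1.00 mM |
| temperature | 15 °C | 32 °C | 45 °C | 20 °C |
| remark | run made earlier | run made earlier |  |  |
| time |  |  | 25 h | 25 h |

| run | time / h | target / % |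
|---|---|---|
| noon | 6.00 | 34.4 |
| noon | 12.0 | 36.7 |
| noon | 20.0 | 34.7 |
| noon | 40.0 | 30.4 |
| noon | 48.0 | 32.2 |
| noon | 96.0 | 24.0 |
| autumn | 2.50 | 22.9 |
| autumn | 8.00 | 17.4 |
| autumn | 15.0 | 12.7 |
| autumn | 20.0 | 8.6 |
| autumn | 30.0 | 5.5 |
| autumn | 40.0 | 3.0 |

(each reading ± 1 percentage point)

- the flask that comes out highest in amount of target, in percent of the starting material charged, or "all alike" when all lie within 1.5 percentage points (teal / green / all alike)
- target at the end, in percent of the starting material charged, teal
- target at the end, in percent of the starting material charged, green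

Past the peak, each run gives a rate from two readings: the logarithm of their ratio over the time between them. Temperature is then carried by the Arrhenius law, on the assumption that the difference in concentration between the two runs plays no part.

k(noon) = 0.00506 /h, k(autumn) = 0.0542 /h

Ea = 102 kJ/mol

k(green) = 0.0105 /h, k(teal) = 0.280 /h

The fade constant of green, the first-order rate at which target falls past its peak, is reckoned from scattered readings and used as a pseudo-first-order constant.

Two extreme greens can be solved in the head. Green's 20 °C lies nearer noon's 15 °C than autumn's 32 °C, so both borrow noon's highest reading, although noon held half green's charge. In one extreme, target stands at that share and never fades. In the other, it holds that share from the first moment and fades throughout: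

c(target) = 36.7% unfaded, or 28.3% of the charge faded

Noon's highest reading stands at 12.0 h, earlier than 25 h, so my reckoning lets green fade for part of the time and puts it between the two. My own figure is the middle, 32.5%. Teal keeps 0.0912% of its peak under full fading, less than green's 76.9%.

The forecast names green, with 0.1% for teal and 17% for green, and says that the two peaks “suggests a ceiling in absolute amount”. Mine holds the share, not the amount.

Green ends highest, at 33.1% against 0.116% for teal.

    second substrate + protic impurity → quenched substrate (k = 0.424 /M/min, Ea = 70.0 kJ/mol)
    starting material + coupling partner ⇌ target (K = 73.0 /M, k = 0.351 /M/min, Ea = 66.0 kJ/mol, ΔH = −40.0 kJ/mol)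
    2 starting material → homo dimer (k = 8.90 × 10⁻⁵ /M/min, Ea = 86.0 kJ/mol)
    second substrate + coupling partner ⇌ second product (K = 10.2 /M, k = 0.0261 /M/min, Ea = 67.0 kJ/mol, ΔH = −6.00 kJ/mol)
    coupling partner → decomposed reagent (k = 4.66 × 10⁻⁴ /min, Ea = 88.0 kJ/mol)
    (constants at 20 °C)

Neither flask has come to rest at 25 h. Left until 250 h, green's target falls to 5.80%, while its decomposed reagent climbs from 6.09 mM to 23.1 mM. The fade constant, run on from 33.1%, gives 3.15%, less than green holds. In teal, the same rule from 1.53% at 12.5 h gives 0.0462% at 25.0 h, against 0.116% in the flask. By 250 h teal's target stands at 0%, yet its homo dimer has grown from 7.33% to 45.9%.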